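The rate constants were set for the occasion; the result is computed.

**Small charge.** A charge of 0.16 mM of free catalyst has to carry 16 mM of substrate, so on average each catalyst must turn 100 times for full conversion. The question is what slows a turn as by-product gathers.

    partner + free catalyst → catalyst intermediate A (k1 = 6600 M⁻¹ s⁻¹)
    substrate + catalyst intermediate A ⇌ catalyst intermediate B (K2 = 110 M⁻¹, k2 = 100 M⁻¹ s⁻¹)
    catalyst intermediate B ⇌ catalyst intermediate C (K3 = 0.86, k3 = 2.9 s⁻¹)
    catalyst intermediate C ⇌ by-product + catalyst intermediate D (K4 = 0.0076 M, k4 = 3.7 s⁻¹)
    catalyst intermediate D → free catalyst + product (k5 = 1.5 s⁻¹)
    2 catalyst intermediate B ⇌ resting dimer, settled at all times (K6 = 12000 M⁻¹)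

| setting | zeta | epsilon | beta | eta |
|---|---|---|---|---|
| substrate | 16 mM | 16 mM | 16 mM | 16 mM |
| partner | 16.0 mM | 16.0 mM | 16.0 mM (fed, over 2.50 min) | 16.0 mM |
| free catalyst | 0.16 mM | 0.16 mM | 0.16 mM | 0.16 mM |
| remark | one stirred flow tank at steady state, fed with the mixture as stated, mean residence time 2.5 min | a closed flask charged with all of it at once and left for 2.5 min | a stirred flask in which partner is dosed at a steady rate over 2.50 min without added volume, worked up at 2.5 min | one stirred flow tank at steady state, fed with the mixture as stated, mean residence time 12.5 min |
| time |  | 2.5 min | 2.5 min |  |

- the set-up with the highest amount of product at the outlet or at the end, in percent of the substrate put in ("none" if the first two lie within 2 percentage points) (zeta / epsilon / beta / eta / none)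
- amount of product at the outlet or at the end, in percent of the substrate put in, zeta
- amount of product at the outlet or at the end, in percent of the substrate put in, epsilon
- amount of product at the outlet or at the end, in percent of the substrate put in, beta
- amount of product at the outlet or at the end, in percent of the substrate put in, eta

- percentages count the substrate that a species holds: one resting dimer counts as two
- a step written with two of one species runs at k times the square of its concentration and takes two of it each time
- the stated concentrations are those of everything mixed, before any reaction; amounts are the same in each set-up
- the feed brings no volume worth counting
- run time (epsilon): 2.5 min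

**Two exits.** Catalyst intermediate D goes forward at 1.5 s⁻¹, or it takes up by-product and returns to catalyst intermediate C at 487 M⁻¹ s⁻¹ times the by-product concentration b. Divide one rate by the other and both time and the concentration of D drop out. The by-product level at which D goes back as often as forward, the return concentration b*, is 3.08 mM. The forward share is then one over one plus b/b*, the form of product inhibition, here by the by-product. That level is 19.2% of the substrate charge, and no by-product is charged, so b follows product to within the catalyst charge.

**Turn time.** Take zeta, the tank with mean residence time 2.5 min, where b must equal the turnover rate r times that time. In a steady cycle each form holds r times its stay. I try b at 4.62 mM in zeta, which is b* and half again, with substrate at 11.4 mM. Working backwards round the cycle, the stays are 0.667 s for D, 0.676 s for C, 1.13 s for catalyst intermediate B and 1.78 s for catalyst intermediate A. Free catalyst stays 0.0133 s, far less than these, so I drop it. The turn time T is 4.25 s, which gives r = 0.0376 mM s⁻¹ and, over the residence time, 5.64 mM of by-product. That is more than the trial, so this reckoning puts zeta between 28.9% and 35.2% of the charge.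

**Weak link.** That sum treats all catalyst as cycling, but two of B pair into the resting dimer. Adding the catalyst held there makes the balance quadratic in r, and its root is 0.0308 mM s⁻¹. The resting dimer in zeta then holds 0.0291 mM of catalyst, counted two per dimer. Over the residence time this gives 4.62 mM, level with the trial, so the balance closes and I commit to 28.9% for zeta.

**The forecast.** The forecast gives 28.7% for zeta, 33.9% for epsilon, 33.3% for beta and 70.3% for eta, with eta best, holding that “the five-times-longer residence time in eta wins clearly”.

**The flask.** The simulation gives 28.6% for zeta, 34.3% for epsilon, 33.6% for beta and 70.4% for eta, with eta best; my figure for zeta was 28.9%. With one by-product per product, and to within the catalyst charge, the zeta outlet holds about 4.58 mM of by-product, which is 1.49 times b*, so D goes forward on 40.2% of its visits. With the return of by-product and D to C struck out, zeta gives 39.9%. In eta, about 11.3 mM of by-product is 3.67 times b*, and the forward share of D is 21.4%.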